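Readings and results are calculated from invented constants; noise was put on by code.

Over 8.0 d at constant temperature, each D can take up G twice, going to Z and then to E. Larch and oak must foretell three flasks.

| setting | larch | oak | violet | red | teal |
|---|---|---|---|---|---|
| D | 0.050 M | 0.050 M | 0.050 M | 0.050 M | 0.050 M |
| G | 0.028 M | 0.13 M | 0.0400 M | 0.200 M | 0.0500 M |
| remark | run made earlier | run made earlier |  |  |  |
| time |  |  | 8.0 d | 8.0 d | 8.0 d |

| run | time / d | E / % | Z / % |
|---|---|---|---|
| larch | 2.08 | 4.0 | 22.8 |
| larch | 4.00 | 6.0 | 29.6 |
| larch | 6.00 | 7.6 | 32.6 |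
| larch | 8.00 | 9.5 | 33.5 |
| oak | 2.08 | 38.3 | 37.6 |
| oak | 4.00 | 62.3 | 28.1 |
| oak | 6.00 | 75.5 | 18.8 |
| oak | 8.00 | 84.4 | 13.3 |

(readings scatter by 0.5 percentage points)

- which of these holds the largest part of the D at the end of violet (E / D / Z)
- which of these holds the largest part of the D at the end of red (E / D / Z)
- which of these holds the largest part of the D at the end of teal (E / D / Z)
- final E in red, as a percentage of the D charged

- steps under discussion: D + G <-> L + Z; Z + G <-> L + E; Z -> Q; L -> X

Count everything in fractions of the D charge, with g for G, so that g falls by Z + 2E. Take the main step first: D decays as exp(-s), where the clock s is a rate multiplied by g summed over time. This is pseudo-first-order while g holds still. Oak at 2.08 d leaves D as the remainder, 24.1%, so its clock reads 1.42. Its mean g is 2.03, which gives the clock rate per unit g, 0.337 d⁻¹.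

Now add the second step at the same speed: Z = s·exp(-s) and E = 1 - (1 + s)·exp(-s). Oak's Z reads 37.6%, more than the 34.3% this gives, so the second step is somewhat slower, and the reckoning accepts that error. Z overtakes D at clock one, which costs 0.896 of g. Violet's charge of 0.800 is less than that, so D leads there. Teal's 1.00 is more, so its charge lets Z pass D with 0.104 of g to spare. The time of that crossing is not reckoned here, and Z is taken to lead teal at the end, narrowly.

Next comes the fall of G in red. A first round holds g at 4.00, so the clock reaches 10.8. But D is the limiting reagent, and g ends near 2.00. The second round runs the clock on that floor and adds the G above the floor while it lasted: first exchanges come on average at clock one and second exchanges at clock two, read at the first-round rate, which adds 0.750. The clock becomes 6.14, less than the first round, and E is 98.5%. Oak's E and Z leave 2.30% for D and Q together at 8.00 d, so Q stays out of the reckoning; the way back and the loss of L to X are left out untested.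

The forecast names D, E and Z for violet, red and teal, and 98% for E in red, where “G is in large excess”.

Violet ends with D at 44.2%, teal with Z at 39.7%, and red with E at 98.5%.

    D + G ⇌ L + Z (K = 8.40, k = 8.67 × 10⁻⁵ L mol⁻¹ s⁻¹)
    Z + G ⇌ L + E (K = 90.2, k = 7.08 × 10⁻⁵ L mol⁻¹ s⁻¹)
    Z → Q (k = 2.20 × 10⁻⁹ s⁻¹)
    L → X (k = 8.78 × 10⁻⁶ s⁻¹)

The neighbouring flask is red read at 5.0 d. With the same clock rate and the same added part, the clock reads 4.12. That gives E at 91.7% and Z at 6.68%. Red's E has moved 5 points from its value at 8.0 d when read at 5.33 d, and the neighbour holds Z at 6.65% and E at 92.2%.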